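The constants used here are made up; no experiment stands behind them.

Divide the rate at which Q goes to Z by the rate at which it goes to X and time drops out, so you can reckon the split of the charge before asking how long anything takes.

    Q → X, rate k1*[Q]/(1 + ([Q]/sat1)) (sat1 = 1.03 mM, k1 = 4.20 s⁻¹, Ea1 = 64.0 kJ mol⁻¹)
    Q ⇌ Z (K2 = 11.7, k2 = 0.0632 s⁻¹, Ea2 = 89.0 kJ mol⁻¹, ΔH2 = −25.0 kJ mol⁻¹)
    (constants at 60 °C)

in all of them: Q 10 mM; time 20 s
- zeta: temperature 60 °C
- delta: temperature 30 °C
- beta: at 90 °C until 6.0 s, from then on at 30 °C
- gamma: temperature 90 °C

- the constants hold at 60 °C; other temperatures follow from the activation energies and enthalpies

- the flask with the highest amount of X, in percent of the Q charged ("all alike" if they lie within 1.5 percentage points) (zeta / delta / beta / gamma / all alike)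
- final X, as a percentage of the Q charged, in zeta
- final X, as a percentage of the Q charged, in delta
- final X, as a percentage of the Q charged, in beta
- final X, as a percentage of the Q charged, in gamma

Here is my own ladder, within each flask the faster rung first. While Q stands well above the saturation constant, as the charge of 10 mM does against 1.03 mM, the step to X runs at a nearly flat rate, the rate constant times the saturation constant, so the charge over that rate gives a flat-rate estimate of the drain time: 0.343 s in gamma, 2.31 s in zeta and 22.7 s in delta. The next rung is the return time of Z to Q, the equilibrium constant over the forward constant: 6.18 s in gamma, 185 s in zeta and 181 min in delta. Gamma, zeta and delta each drain faster than they return, so you can treat the split first and the return afterwards.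

With x the fraction of the charge still Q, and the return set aside, Z made per X made is the ratio of the second step's forward constant to the first step's constant, times one plus x times the charge over the saturation constant. At the start of delta, the making of X runs 15 times as fast as the forward loss of Q to Z. Taking x at 0.5 gives 0.0361 for delta; call this the split ratio, Z made per X made over a whole drain, a selectivity factor. It is 0.0881 in zeta and 0.186 in gamma, since from delta to gamma the second step gains a factor 340 against the first step's 66. In my reckoning a split ratio m puts m/(1+m) of the charge into Z, which I then let decay on its return time. So I expect X of 92.7% in zeta and 99.4% in gamma. Beta drains at gamma's temperature, so it takes gamma's split ratio, and its return runs at gamma's pace until 6.0 s and then slows to delta's, giving 94.1%. Gamma comes out highest of these. For delta I commit to no figure, since its drain time is longer than the 20 s allowed.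

The forecast says gamma, with 93% in zeta, 73.6% in delta, 93.8% in beta and 99.3% in gamma, on the ground that “Only at 90 °C is the return from Z fast enough to drain it into X within 20 s”.

The simulation gives gamma, with 92.8% in zeta, 73.5% in delta, 93.9% in beta and 99.3% in gamma.

At 20.0 s delta holds Q 23.4%, and its Z per X, 0.0428, stands above the split ratio 0.0361. The neighbouring flask is delta itself read at 50 s, and there Q stands at 0%. Its Z per X is 0.0356, close to the split ratio. The same reckoning puts 3.48% of the charge in Z, and that flask reads Z 3.44%.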